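I cannot count chains in Wednesday's or Sunday's run, since the tables give G and J but no number of chains begun, so I reckon length from the charge.

the same everywhere: G 1.5 M
- Wednesday's: Q 0.030 M; D 1.9 mol%; run made earlier
- Sunday's: Q 0.030 M; D 5.9 mol%; run made earlier
- dawn: Q 0.0300 M; D 1.3 mol%; time 8.0 d
- autumn: Q 0.0300 M; D 5 mol%; time 8.0 d

- Wednesday's (time / d: J / %, G / %): 0.625: 1.2, 97.2; 1.25: 4.2, 93.3; 2.08: 12.5, 85.5; 2.50: 17.5, 80.8; 3.00: 23.2, 74.4; 4.00: 37.4, 61.2
- Sunday's (time / d: J / %, G / %): 0.333: 0.5, 97.8; 0.500: 2.2, 96.0; 0.833: 5.7, 92.1; 1.67: 23.2, 74.1; 2.50: 43.8, 54.1; 4.00: 74.8, 23.2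

(scatter of a reading: 0.3 percentage points)

1. which of the two ends with the longer chains by the average number of monomer units in a chain (chains begun, living or dead) ("neither" if they lie within 10%) (dawn / autumn / neither)
2. average number of monomer units in a chain (chains begun, living or dead) at the end, dawn
3. average number of monomer units in a chain (chains begun, living or dead) at the end, autumn

- the average divides the monomer in chains by the number of chains begun, living and dead together
- the numbers in the tables scatter by 0.3 percentage points (one standard deviation)
- the earlier runs do not show the number of chains; that part of a forecast is a guess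

With J and the loading w as fractions of the G charged, f the share of D spent, and one chain per spent D:

length = (J / f) / w

G charged per D charged is 76.9 for dawn and 20.0 for autumn; this charge ratio (the monomer-to-initiator ratio) is what I carry.

I turn the loading first. By hand, more D cuts the charge ratio in proportion and raises J. From Wednesday's run to Sunday's the loading grows by a factor 3.11, which is more than the factor 2.00 on J at 4.00 d, so J times the charge ratio goes from 19.7 to 12.7.

Then I turn the time. By hand, ln((J+G)/G) should follow the loading times the square of the time, and I assume f is common to both flasks at one time. Scaling Wednesday's last reading to dawn and Sunday's to autumn gives: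

dawn: ln((J+G)/G) = 1.31, J = 71.9%

autumn: ln((J+G)/G) = 4.88, J = 97.3%

With f cancelling:

dawn / autumn = 2.84

I commit to dawn, well outside the 10% margin.

The forecast says dawn, with 75 for dawn and 32 for autumn, and of its unshaded lengths it says: "The efficiency is unknown, and Q might start chains, so I shade these lower." Its ratio of 2.34 is smaller than mine.

    D → E (k = 0.00650 h⁻¹)
    G + Z → J + Z, rate k2*[Z]*[G] (k = 0.700 M⁻¹ h⁻¹)
    G + E → Z + J (k = 0.250 M⁻¹ h⁻¹)
    Q + G → X (k = 0.110 M⁻¹ h⁻¹)

The flask gives dawn, with 72.1 for dawn and 31.8 for autumn, a ratio of 2.27, which stands with the forecast's and below mine. At 8.00 d dawn holds J at 65.4% and D at 28.7% of its charge, so the charge ratio gives 70.5 against the simulated 72.1. The neighbour with 2.5 M of G keeps dawn's loading and so its charge ratio of 76.9; with J at 83.1% and D at 28.7% the same line gives 89.6, and that flask stands at 92.0.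

The readings are simulated for substances that don't exist; the scatter is artificial.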